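**Strategy.** Ring A (C1–C5, C10) is a bare cyclohexane in which two quaternary carbons, C4 and C10, flank the C5 methine. Returning C4 from C5 to C10 uncovers a 1,2,2-trimethylcyclopentyl carbinol, the core of camphoric acid. In the key step a C5 triflate ionises with an antiperiplanar 1,2-shift of C4, which enlarges the cyclopentane to ring A. The C10 cation so formed is captured by a tethered Z-allylsilane ester. One operation thus creates ring A, closes ring B, sets C5, C9 and C10, and leaves the C8 exocyclic methylene. The precursor is a monocyclic cyclopentyl carbinol with an open chain. C11 follows from a Felkin-controlled vinylogous aldol reaction.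

Key step: step 6

Remark: labdane numbering of the target (C1–C20) is used for the same carbon atoms in every precursor. (1S,3R)-(−)-Camphoric acid is taken as a commercial chiral-pool compound.

Step 1
Reactants: 1 (1S,3R)-(−)-camphoric acid
Product: 4 (1S)-1,2,2-trimethylcyclopentane-1-carboxylic acid, via camphoric anhydride 2 (not isolated), via Barton ester 3 (not isolated)
Conditions: DCC (1.05 equiv), 1-hydroxypyridine-2(1H)-thione, DMAP (cat.), CH2Cl2, 0 °C to rt, dark; then t-BuSH, hν (tungsten lamp), rt
Reagents that add atoms: none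
Why: Barton reductive decarboxylation: the cis-diacid closes to anhydride 2, the thiohydroxamic acid opens it at the far less hindered secondary carbonyl, and photolysis of ester 3 with the thiol replaces that carboxyl by hydrogen, so the future C3 becomes CH2 while the quaternary stereocentre (future C10) is untouched.

Step 2
Reactants: 4 (1S)-1,2,2-trimethylcyclopentane-1-carboxylic acid
Product: 5 1-[(1S)-1,2,2-trimethylcyclopentyl]ethan-1-one
Conditions: MeLi (3 equiv), Et2O, 0 °C to reflux; inverse quench into aq. NH4Cl
Reagents that add atoms: methyllithium [Li]C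
Why: Addition of methyllithium to a lithium carboxylate stops at the stable geminal dialkoxide, which collapses to the methyl ketone only on work-up, a standard ketone synthesis that tolerates hindered tertiary acids.

Step 3
Reactants: 5 1-[(1S)-1,2,2-trimethylcyclopentyl]ethan-1-one
Product: 6 1-[(1S)-1,2,2-trimethylcyclopentyl]pent-4-yn-1-one
Conditions: LDA, THF, −78 °C; propargyl bromide, DMPU, −78 to 0 °C
Reagents that add atoms: propargyl bromide C#CCBr
Why: Kinetic enolate alkylation: the ketone can enolise only towards its methyl group (future C6), and the unhindered lithium enolate is alkylated by the reactive propargylic bromide in an SN2 reaction.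

Step 4
Reactants: 6 1-[(1S)-1,2,2-trimethylcyclopentyl]pent-4-yn-1-one
Product: 9 methyl (2Z)-6-oxo-6-[(1S)-1,2,2-trimethylcyclopentyl]-3-[(trimethylsilyl)methyl]hex-2-enoate, via alkenylcopper 7 (not isolated), via carboxylic acid 8 (not isolated)
Conditions: Me3SiCH2MgCl, CuBr·SMe2, Et2O/Me2S, −45 °C; 6, −25 °C; CO2, P(OEt)3 (cat.), DMPU, −25 °C to rt; aq. NH4Cl/citric acid; crude acid: MeI, K2CO3, DMF, rt
Reagents that add atoms: (trimethylsilyl)methylmagnesium chloride C[Si](C)(C)C[Mg]Cl; carbon dioxide O=C=O; iodomethane CI
Why: Syn-carbocupration of a terminal alkyne puts the silylmethyl group on the internal carbon (C8) and copper on the terminal carbon (C9) on the same side, and carboxylation with retention followed by O-methylation gives the Z-allylsilane ester, while organocopper reagents leave the hindered ketone alone.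

Step 5
Reactants: 9 methyl (2Z)-6-oxo-6-[(1S)-1,2,2-trimethylcyclopentyl]-3-[(trimethylsilyl)methyl]hex-2-enoate
Product: 10 methyl (2Z,6S)-6-hydroxy-6-[(1S)-1,2,2-trimethylcyclopentyl]-3-[(trimethylsilyl)methyl]hex-2-enoate
Conditions: (R)-Me-CBS (20 mol%), BH3·SMe2, THF, −20 to 0 °C; MeOH, then aqueous work-up
Reagents that add atoms: none
Why: Corey–Bakshi–Shibata reduction: the catalyst tells the very large tert-alkyl group from the CH2 chain as it does in tert-butyl ketones, so the (R)-catalyst should give the 5S carbinol under reagent control, and borane spares the conjugated ester and its alkene.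

Step 6
Reactants: 10 methyl (2Z,6S)-6-hydroxy-6-[(1S)-1,2,2-trimethylcyclopentyl]-3-[(trimethylsilyl)methyl]hex-2-enoate
Product: 13 methyl (1S,4aS,8aS)-5,5,8a-trimethyl-2-methylidenedecahydronaphthalene-1-carboxylate, via triflate 11 (not isolated), via tertiary cation 12 (not isolated)
Conditions: Tf2O, 2,6-di-tert-butyl-4-methylpyridine, CH2Cl2, −78 to 0 °C
Reagents that add atoms: none
Why: The alcohol is triflated in situ and the neopentylic secondary triflate 11 ionises with antiperiplanar 1,2-migration of the quaternary ring carbon C4 from C10 to C5 (Wagner–Meerwein shift, cyclopentane to cyclohexane, as in solvolytic cyclopentylcarbinyl enlargements such as the D-homoannulation of 20-sulfonyloxy steroids), giving the tertiary C10 cation 12, the cation that also lies on the path of farnesyl-type polyene cyclisations. C9 of the allylsilane then attacks C10 in a 6-endo-trig closure of ring B through a chair–chair array, and loss of the silyl group to triflate from the β-silyl cation fixes the alkene as the C8 exocyclic methylene (allylsilane-terminated cation–olefin cyclisation). C5 is set by inversion at the CBS-derived carbinol carbon; C10 is set by attack of C9 on the lobe opposite the departing C4, which for the (5S,10S) precursor is the trans-decalin face whether the events are concerted or stepwise; C9 follows from the Z alkene geometry, which places CO2Me equatorial. The step needs migration of C4 in preference to C1 or the methyl group: C4 is the most substituted and best charge-bearing migrating carbon, and only its shift breaks the congested bond between the two quaternary carbons. Direct π-participation at C5 would be a 5-endo closure and SN2 attack is blocked by the neopentyl environment, so ionisation with rearrangement is the open channel. The hindered pyridine buffers the triflic acid, so neither protodesilylation nor migration of the exocyclic alkene into conjugation should occur.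

Step 7
Reactants: 13 methyl (1S,4aS,8aS)-5,5,8a-trimethyl-2-methylidenedecahydronaphthalene-1-carboxylate
Product: 14 (1S,4aS,8aS)-5,5,8a-trimethyl-2-methylidenedecahydronaphthalene-1-carbaldehyde (albicanal)
Conditions: DIBAL-H (1.1 equiv), CH2Cl2, −78 °C; MeOH, then aq. Rochelle salt
Reagents that add atoms: none
Why: Partial reduction of an ester with DIBAL-H: at −78 °C the hindered tetrahedral aluminium hemiacetal survives until the quench, and the neutral tartrate work-up avoids epimerisation at C9 or conjugation of the alkene.

Step 8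
Reactants: 15 methyl 3-methylbut-2-enoate
Product: 16 1-methoxy-3-methyl-1-(trimethylsilyloxy)buta-1,3-diene
Conditions: LDA, THF, −78 °C; Me3SiCl, −78 °C to rt
Reagents that add atoms: chlorotrimethylsilane C[Si](C)(C)Cl
Why: γ-Deprotonation of the senecioate with LDA gives the extended lithium dienolate, which chlorotrimethylsilane silylates on oxygen (silyl ketene acetal formation), and the ketene acetal geometry is of no consequence.

Step 9
Reactants: 14 albicanal; 16 1-methoxy-3-methyl-1-(trimethylsilyloxy)buta-1,3-diene
Product: 17 methyl (2E,5S)-5-hydroxy-3-methyl-5-[(1S,4aS,8aS)-5,5,8a-trimethyl-2-methylidenedecahydronaphthalen-1-yl]pent-2-enoate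
Conditions: BF3·OEt2, CH2Cl2, −78 °C; aq. NaHCO3; brief citric acid/MeOH to cleave any silyl ether
Reagents that add atoms: none
Why: Vinylogous Mukaiyama aldol reaction: under BF3 activation the dienol ether reacts at its γ-terminus through an open transition state in its s-trans form, which gives the E-enoate, and Felkin–Anh attack anti to the quaternary C10 past the C9 hydrogen sets 11S.

Step 10
Reactants: 17 methyl (2E,5S)-5-hydroxy-3-methyl-5-[(1S,4aS,8aS)-5,5,8a-trimethyl-2-methylidenedecahydronaphthalen-1-yl]pent-2-enoate
Product: 18 methyl (11S)-11-acetoxylabda-8(17),13E-dien-15-oate (target)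
Conditions: Ac2O, pyridine, DMAP (cat.), CH2Cl2, rt
Reagents that add atoms: acetic anhydride CC(=O)OC(C)=O
Why: DMAP-catalysed acetylation (nucleophilic catalysis) esterifies the hindered secondary alcohol under conditions too mild for elimination of the δ-acetoxy enoate or for epimerisation.

**Compound list**

1 | (1S,3R)-(−)-camphoric acid | OC(=O)[C@@]1(C)CC[C@@H](C(=O)O)C1(C)C | starting material
2 | (1S,5R)-1,8,8-trimethyl-3-oxabicyclo[3.2.1]octane-2,4-dione (camphoric anhydride) | O=C1OC(=O)[C@@]2(C)CC[C@@H]1C2(C)C | intermediate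
3 | (1S,3R)-1,2,2-trimethyl-3-{[(2-thioxopyridin-1(2H)-yl)oxy]carbonyl}cyclopentane-1-carboxylic acid (Barton ester) | OC(=O)[C@@]1(C)CC[C@@H](C(=O)ON2C=CC=CC2=S)C1(C)C | intermediate
4 | (1S)-1,2,2-trimethylcyclopentane-1-carboxylic acid | OC(=O)[C@@]1(C)CCCC1(C)C | intermediate
5 | 1-[(1S)-1,2,2-trimethylcyclopentyl]ethan-1-one | CC(=O)[C@@]1(C)CCCC1(C)C | intermediate
6 | 1-[(1S)-1,2,2-trimethylcyclopentyl]pent-4-yn-1-one | C#CCCC(=O)[C@@]1(C)CCCC1(C)C | intermediate
7 | (Z)-alkenylcopper, Cu on C9 cis to CH2SiMe3 | [Cu]/C=C(\C[Si](C)(C)C)CCC(=O)[C@@]1(C)CCCC1(C)C | intermediate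
8 | (2Z)-6-oxo-6-[(1S)-1,2,2-trimethylcyclopentyl]-3-[(trimethylsilyl)methyl]hex-2-enoic acid | OC(=O)/C=C(\C[Si](C)(C)C)CCC(=O)[C@@]1(C)CCCC1(C)C | intermediate
9 | methyl (2Z)-6-oxo-6-[(1S)-1,2,2-trimethylcyclopentyl]-3-[(trimethylsilyl)methyl]hex-2-enoate | COC(=O)/C=C(\C[Si](C)(C)C)CCC(=O)[C@@]1(C)CCCC1(C)C | intermediate
10 | methyl (2Z,6S)-6-hydroxy-6-[(1S)-1,2,2-trimethylcyclopentyl]-3-[(trimethylsilyl)methyl]hex-2-enoate | COC(=O)/C=C(\C[Si](C)(C)C)CC[C@H](O)[C@@]1(C)CCCC1(C)C | intermediate
11 | triflate of 10 | COC(=O)/C=C(\C[Si](C)(C)C)CC[C@H](OS(=O)(=O)C(F)(F)F)[C@@]1(C)CCCC1(C)C | intermediate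
12 | ring-enlarged 1,3,3-trimethylcyclohexyl cation (C10+) carrying the allylsilane chain at (R)-C5 | COC(=O)/C=C(\C[Si](C)(C)C)CC[C@H]1C(C)(C)CCC[C+]1C | intermediate
13 | methyl (1S,4aS,8aS)-5,5,8a-trimethyl-2-methylidenedecahydronaphthalene-1-carboxylate | C=C1CC[C@H]2C(C)(C)CCC[C@]2(C)[C@H]1C(=O)OC | intermediate
14 | (1S,4aS,8aS)-5,5,8a-trimethyl-2-methylidenedecahydronaphthalene-1-carbaldehyde (albicanal) | C=C1CC[C@H]2C(C)(C)CCC[C@]2(C)[C@H]1C=O | intermediate
15 | methyl 3-methylbut-2-enoate | COC(=O)C=C(C)C | starting material
16 | 1-methoxy-3-methyl-1-(trimethylsilyloxy)buta-1,3-diene | C=C(C)C=C(OC)O[Si](C)(C)C | intermediate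
17 | methyl (2E,5S)-5-hydroxy-3-methyl-5-[(1S,4aS,8aS)-5,5,8a-trimethyl-2-methylidenedecahydronaphthalen-1-yl]pent-2-enoate | C=C1CC[C@H]2C(C)(C)CCC[C@]2(C)[C@H]1[C@H](C/C(C)=C/C(=O)OC)O | intermediate
18 | methyl (11S)-11-acetoxylabda-8(17),13E-dien-15-oate | C=C1CC[C@H]2C(C)(C)CCC[C@]2(C)[C@H]1[C@H](C/C(C)=C/C(=O)OC)OC(C)=O | target

Total step count: 10. Longest linear sequence: 9 (steps 1–7, 9 and 10).

**Steps most likely to fail**

**Step 6.** Several processes could divert the cascade.
- The methyl group or C1 may migrate in place of C4.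
- The C10 cation may lose a proton or suffer a hydride shift before the ester-deactivated allylsilane closes ring B.
- Closure may occur on the wrong face and give a cis-decalin.

The fallback separates ring enlargement from ring closure into two individually known operations. It sets out from 6 and returns at 13. CBS reduction of 6 with the (R)-catalyst and catecholborane gives (1S)-1-[(1S)-1,2,2-trimethylcyclopentyl]pent-4-yn-1-ol F1. MsCl/Et3N gives (1S)-1-[(1S)-1,2,2-trimethylcyclopentyl]pent-4-yn-1-yl methanesulfonate F2. Buffered solvolysis (acetone–water, CaCO3, reflux) effects the same Wagner–Meerwein enlargement with capture of the cation by water and gives (2S)-2-(but-3-yn-1-yl)-1,3,3-trimethylcyclohexan-1-ol F3. Either epimer at the carbinol carbon serves, and migration isomers can be removed at this stage. The sequence of step 4, with one extra equivalent of the copper reagent for the hydroxyl group, gives methyl (2Z)-5-[(1S)-2-hydroxy-2,6,6-trimethylcyclohexyl]-3-[(trimethylsilyl)methyl]pent-2-enoate F4. SnCl4 in CH2Cl2 at −78 °C ionises the tertiary alcohol, and the allylsilane closes ring B to 13.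

**Step 4.** Addition of the silylmethylcopper reagent to the alkyne may be sluggish or poorly regioselective, and the alkenylcopper may be captured incompletely by CO2.

The fallback builds the Z-allylsilane by cross-coupling instead of carbometalation. It sets out from 6 and returns at 9. Palladium-catalysed oxidative methoxycarbonylation of the terminal alkyne (PdCl2 cat., CuCl2, NaOAc, CO, MeOH) gives methyl 6-oxo-6-[(1S)-1,2,2-trimethylcyclopentyl]hex-2-ynoate F5. Anti-hydroiodination (NaI, AcOH, 110 °C) gives methyl (2Z)-3-iodo-6-oxo-6-[(1S)-1,2,2-trimethylcyclopentyl]hex-2-enoate F6. Negishi coupling with Me3SiCH2ZnCl and Pd(PPh3)4 proceeds with retention to 9.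

**Step 9.** Three things may go wrong.
- The dienolate may react through its α-carbon or its s-cis form, which leads to the Z-enoate and lactonisation.
- Facial selectivity at C11 may be poor.
- The Lewis acid may move the exocyclic alkene of the aldehyde into conjugation.

The fallback sets the carbinol centre under reagent control and builds the E-enoate from an alkyne. It sets out from 14 and returns at 17. Propargylation with allenylboronic acid pinacol ester under a chiral BINOL-derived phosphoric acid gives (1S)-1-[(1S,4aS,8aS)-5,5,8a-trimethyl-2-methylidenedecahydronaphthalen-1-yl]but-3-yn-1-ol F7. Zirconium-catalysed carboalumination (Me3Al, Cp2ZrCl2) followed by iodine gives (1S,3E)-4-iodo-3-methyl-1-[(1S,4aS,8aS)-5,5,8a-trimethyl-2-methylidenedecahydronaphthalen-1-yl]but-3-en-1-ol F8; the 1,1-disubstituted alkene is inert to this reagent. Palladium-catalysed methoxycarbonylation (CO, MeOH, Et3N) gives 17 with retention of the E geometry.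

**Further compounds**

F1 | step 6 | (1S)-1-[(1S)-1,2,2-trimethylcyclopentyl]pent-4-yn-1-ol | C#CCC[C@H](O)[C@@]1(C)CCCC1(C)C
F2 | step 6 | (1S)-1-[(1S)-1,2,2-trimethylcyclopentyl]pent-4-yn-1-yl methanesulfonate | C#CCC[C@H](OS(C)(=O)=O)[C@@]1(C)CCCC1(C)C
F3 | step 6 | (2S)-2-(but-3-yn-1-yl)-1,3,3-trimethylcyclohexan-1-ol | C#CCC[C@H]1C(C)(C)CCCC1(C)O
F4 | step 6 | methyl (2Z)-5-[(1S)-2-hydroxy-2,6,6-trimethylcyclohexyl]-3-[(trimethylsilyl)methyl]pent-2-enoate | COC(=O)/C=C(\C[Si](C)(C)C)CC[C@H]1C(C)(C)CCCC1(C)O
F5 | step 4 | methyl 6-oxo-6-[(1S)-1,2,2-trimethylcyclopentyl]hex-2-ynoate | COC(=O)C#CCCC(=O)[C@@]1(C)CCCC1(C)C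
F6 | step 4 | methyl (2Z)-3-iodo-6-oxo-6-[(1S)-1,2,2-trimethylcyclopentyl]hex-2-enoate | COC(=O)/C=C(\I)CCC(=O)[C@@]1(C)CCCC1(C)C
F7 | step 9 | (1S)-1-[(1S,4aS,8aS)-5,5,8a-trimethyl-2-methylidenedecahydronaphthalen-1-yl]but-3-yn-1-ol | C=C1CC[C@H]2C(C)(C)CCC[C@]2(C)[C@H]1[C@H](CC#C)O
F8 | step 9 | (1S,3E)-4-iodo-3-methyl-1-[(1S,4aS,8aS)-5,5,8a-trimethyl-2-methylidenedecahydronaphthalen-1-yl]but-3-en-1-ol | C=C1CC[C@H]2C(C)(C)CCC[C@]2(C)[C@H]1[C@H](C/C(C)=C/I)O
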